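## Retrosynthetic overview

1. Target ⇐ late allylic C9–H hydroxylation ⇐ C3 acetate ⇐ reagent-controlled reduction of a (Z)-2-ethylidenecyclopentanone (oplopa-4,10(14)-dien-3-one 8-angelate).
2. Five-membered ring (formed last) ⇐ ring contraction of a cadinane: 1,2-acyl shift of C3 from C4 to C5 in a 3-oxo-4,5-epoxide, the epoxide-triggered counterpart of the cadinane → oplopane step; the extruded C4 carbonyl is then converted into the 4(5)-ene.
3. Ring B of the cadinane (formed second) ⇐ cationic carbonyl-ene closure (C8–C9) of a ring-A aldehyde onto its isopropenyl group, ending in loss of H-14 to the 10(14)-methylene, as in cadinyl cation → γ-cadinene.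
4. Aldehyde ⇐ γ-selective Mukaiyama–Michael/Nef union of the carvone silyl dienol ether with (E)-3-methyl-1-nitrobut-1-ene (brings C7, C8 and the isopropyl group).
5. Ring A and C1 come from (S)-(+)-carvone; ring order: ring A (bought) → ring B → contraction of ring A to the cyclopentane.

Assumption: cadinane numbering is kept for all bicyclic compounds, also after contraction (C1/C6 ring fusion; ring A = C1–C6 with CH3-15 on C4; ring B = C1, C6, C7 (isopropyl), C8, C9, C10 (C14); after contraction C3 is bonded to C5 and C4–C15 is the side chain on C5); β = face of H-6, α = face of H-1; the four starting materials are bought.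

## Route

Step 1
Reactants: 1 (S)-(+)-carvone
Product: 3 trimethyl{[(5R)-2-methyl-5-(prop-1-en-2-yl)cyclohexa-1,3-dien-1-yl]oxy}silane, via bromomagnesium dienolate 2 (not isolated)
Conditions: MeMgBr (1.2 equiv), FeCl3 (5 mol %), Et2O, −20 °C; then TMSCl, Et3N, DMPU, −20 → 25 °C
Reagents that add atoms: chlorotrimethylsilane, C[Si](C)(C)Cl
Why: Iron-catalysed Grignard deprotonation at the γ-carbon gives the through-conjugated dienolate, whose O-silylation furnishes the 1-siloxy-1,3-diene (extended silyl dienol ether formation); the existing stereocentre C1 is not touched.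

Step 2
Reactants: 4 isobutyraldehyde; 5 nitromethane
Product: 7 (E)-3-methyl-1-nitrobut-1-ene, via nitro alcohol 6 (not isolated)
Conditions: KOtBu (5 mol %), THF/t-BuOH, 0 °C; then MsCl, Et3N, CH2Cl2, 0 °C
Reagents that add atoms: none
Why: Henry (nitroaldol) reaction followed by mesylation and E1cB elimination gives the more stable E nitroalkene; the carbinol stereocentre of the racemic intermediate is destroyed.

Step 3
Reactants: 3 silyl dienol ether; 7 (E)-3-methyl-1-nitrobut-1-ene
Product: 9 (2S)-3-methyl-2-[(1R,6R)-3-methyl-4-oxo-6-(prop-1-en-2-yl)cyclohex-2-en-1-yl]butanal, via tin nitronate 8 (not isolated)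
Conditions: SnCl4 (1.1 equiv), CH2Cl2, −78 °C; then H2O, THF, 0 → 25 °C
Reagents that add atoms: water, O
Why: Vinylogous Mukaiyama–Michael addition at the γ-terminus C6 of the siloxydiene (the α-terminus is blocked by the methyl group) followed by Nef hydrolysis of the nitronate in the same flask: the nitroalkene adds anti to the C1 isopropenyl group, which sets C6 trans to C1, through the compact endo [4+2]-type transition state with the nitro group under the diene, which sets C7.

Step 4
Reactants: 9 keto aldehyde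
Product: 10 8β-hydroxycadina-4,10(14)-dien-3-one
Conditions: Me2AlCl (2.5 equiv), CH2Cl2, −78 → −20 °C
Reagents that add atoms: none
Why: Lewis-acid-promoted type-2 intramolecular carbonyl-ene (Prins-type cation–olefin) cyclisation closes ring B as a trans-fused chair with the C7 isopropyl equatorial and the aluminium-bound oxygen axial on the H-6 face (this sets C8), because only there can it take a C14 hydrogen, which delivers the 10(14)-methylene just as proton loss from the cadinyl cation does.

Step 5
Reactants: 10 8β-hydroxycadina-4,10(14)-dien-3-one; 11 angelic acid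
Product: 13 3-oxocadina-4,10(14)-dien-8β-yl (2Z)-2-methylbut-2-enoate, via mixed anhydride 12 (not isolated)
Conditions: 11, 2,4,6-trichlorobenzoyl chloride, Et3N, toluene, 25 °C; then 10, 80 °C
Reagents that add atoms: none
Why: Yamaguchi mixed-anhydride esterification acylates the hindered axial alcohol at the unshielded angeloyl carbonyl without a nucleophilic catalyst that would isomerise the Z ester to the tiglate; no stereocentre changes.

Step 6
Reactants: 13 dienone angelate
Product: 14 4α,5α-epoxy-3-oxocadin-10(14)-en-8β-yl (2Z)-2-methylbut-2-enoate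
Conditions: 30 % aq. H2O2, NaOH (0.2 equiv), MeOH, 0 °C
Reagents that add atoms: hydrogen peroxide, OO
Why: Weitz–Scheffer nucleophilic epoxidation touches only the enone (the methylene and the angelate are not electrophilic enough), hydroperoxide adding axially to C5 anti to H-6 to give the α-epoxide, whose two stereocentres are erased again in steps 7 and 8.

Step 7
Reactants: 14 epoxy ketone
Product: 15 3,4-dioxo-oplop-10(14)-en-8β-yl (2Z)-2-methylbut-2-enoate (enol form)
Conditions: BF3·OEt2 (1.2 equiv), CH2Cl2, −30 → 0 °C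
Reagents that add atoms: none
Why: Lewis-acid opening of the epoxide at C5 (cleavage of the C4–O bond is disfavoured by the adjacent carbonyl) with concerted 1,2-acyl shift of C3 from C4 to C5 (Meinwald/semipinacol-type epoxy ketone rearrangement) contracts ring A to the cyclopentane and turns C4 into the acetyl carbon, which is the cadinane-to-oplopane ring contraction; C5 becomes an enolised centre and the other stereocentres are untouched.

Step 8
Reactants: 15 β-diketone
Product: 18 (4Z)-3-oxo-oplopa-4,10(14)-dien-8β-yl (2Z)-2-methylbut-2-enoate, via methyl enol ether 16 (not isolated), via allylic alcohol 17 (not isolated)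
Conditions: HC(OMe)3, CSA (5 mol %), MeOH, 25 °C; then CeCl3·7H2O, NaBH4, −20 °C; then 1 M HCl, THF, 25 °C
Reagents that add atoms: water, O
Why: Acid-catalysed enol etherification under thermodynamic control puts OMe on the ring oxygen (the exocyclic isomer suffers A(1,3) strain with C6/C7), Luche reduction then reduces only the acetyl carbonyl, and acid hydrolysis with loss of water (Stork–Danheiser transposition) gives the 3-oxo-4(5)-ene, Z because a methyl syn to C6 would clash with the equatorial C7 isopropyl.

Step 9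
Reactants: 18 Z enone
Product: 19 (4Z)-3β-hydroxy-oplopa-4,10(14)-dien-8β-yl (2Z)-2-methylbut-2-enoate
Conditions: (R)-2-methyl-CBS-oxazaborolidine (20 mol %), catecholborane (1.5 equiv), toluene, −78 °C
Reagents that add atoms: none
Why: Corey–Bakshi–Shibata reduction with the alkylidene-bearing C5 as the large group and C2 as the small one: the (R)-catalyst delivers hydride to the α face and sets C3 as the 3β (S) alcohol by reagent control, which is needed because the two faces of this ketone are almost equivalent in a trans-hydrindane; catecholborane does not hydroborate the methylene at −78 °C.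

Step 10
Reactants: 19 allylic alcohol
Product: 20 (4Z)-3β-acetoxy-oplopa-4,10(14)-dien-8β-yl (2Z)-2-methylbut-2-enoate
Conditions: Ac2O, pyridine, DMAP (5 mol %), CH2Cl2, 0 → 25 °C
Reagents that add atoms: acetic anhydride, CC(=O)OC(C)=O
Why: DMAP-catalysed acetylation of the only free hydroxyl; no stereocentre changes.

Step 11
Reactants: 20 diester
Product: 21 (4Z)-3β-acetoxy-9α-hydroxy-oplopa-4,10(14)-dien-8β-yl (2Z)-2-methylbut-2-enoate (target CNP0113604.1)
Conditions: SeO2 (0.3 equiv), t-BuOOH (3 equiv), CH2Cl2, 25 °C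
Reagents that add atoms: tert-butyl hydroperoxide, CC(C)(C)OO
Why: Selenium dioxide ene reaction followed by [2,3]-sigmatropic shift (Riley–Sharpless allylic hydroxylation) at the only electron-rich alkene, the 10(14)-methylene (the ethylidene is deactivated by its allylic acetate, and the C9 methylene is preferred over the tertiary C1–H): the axial 9α-hydrogen is removed and oxygen is returned axially on the α face, anti to the axial 8β-angelate, which sets C9.

## Compound list

1 | (S)-(+)-carvone, (5S)-2-methyl-5-(prop-1-en-2-yl)cyclohex-2-en-1-one | CC1=CC[C@@H](CC1=O)C(C)=C | starting material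
2 | bromomagnesium (5R)-2-methyl-5-(prop-1-en-2-yl)cyclohexa-1,3-dien-1-olate | CC1=C(O[Mg]Br)C[C@@H](C(C)=C)C=C1 | intermediate
3 | trimethyl{[(5R)-2-methyl-5-(prop-1-en-2-yl)cyclohexa-1,3-dien-1-yl]oxy}silane | CC1=C(O[Si](C)(C)C)C[C@@H](C(C)=C)C=C1 | intermediate
4 | isobutyraldehyde (2-methylpropanal) | CC(C)C=O | starting material
5 | nitromethane | C[N+](=O)[O-] | starting material
6 | 3-methyl-1-nitrobutan-2-ol (racemic) | CC(C)C(O)C[N+](=O)[O-] | intermediate
7 | (E)-3-methyl-1-nitrobut-1-ene | CC(C)/C=C/[N+](=O)[O-] | intermediate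
8 | trichlorostannyl nitronate of the Michael adduct (C=N geometry not defined) | Cl[Sn](Cl)(Cl)O[N+]([O-])=C[C@@H](C(C)C)[C@@H]1C=C(C)C(=O)C[C@H]1C(C)=C | intermediate
9 | (2S)-3-methyl-2-[(1R,6R)-3-methyl-4-oxo-6-(prop-1-en-2-yl)cyclohex-2-en-1-yl]butanal | O=C[C@@H](C(C)C)[C@@H]1C=C(C)C(=O)C[C@H]1C(C)=C | intermediate
10 | 8β-hydroxycadina-4,10(14)-dien-3-one, (4aR,5S,6R,8aR)-6-hydroxy-3-methyl-8-methylidene-5-(propan-2-yl)-4a,5,6,7,8,8a-hexahydronaphthalen-2(1H)-one | C=C1C[C@@H](O)[C@@H](C(C)C)[C@@H]2C=C(C)C(=O)C[C@@H]12 | intermediate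
11 | angelic acid, (2Z)-2-methylbut-2-enoic acid | C/C=C(/C)C(=O)O | starting material
12 | angelic 2,4,6-trichlorobenzoic anhydride | C/C=C(/C)C(=O)OC(=O)c1c(Cl)cc(Cl)cc1Cl | intermediate
13 | 3-oxocadina-4,10(14)-dien-8β-yl (2Z)-2-methylbut-2-enoate | C=C1C[C@@H](OC(=O)/C(C)=C\C)[C@@H](C(C)C)[C@@H]2C=C(C)C(=O)C[C@@H]12 | intermediate
14 | 4α,5α-epoxy-3-oxocadin-10(14)-en-8β-yl (2Z)-2-methylbut-2-enoate | C=C1C[C@@H](OC(=O)/C(C)=C\C)[C@@H](C(C)C)[C@@H]2[C@@H]3O[C@]3(C)C(=O)C[C@@H]12 | intermediate
15 | 3,4-dioxo-oplop-10(14)-en-8β-yl (2Z)-2-methylbut-2-enoate, written as its 3-hydroxy-3(5)-en-4-one enol | C=C1C[C@@H](OC(=O)/C(C)=C\C)[C@@H](C(C)C)[C@@H]2C(C(C)=O)=C(O)C[C@@H]12 | intermediate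
16 | 3-methoxy-4-oxo-oplopa-3(5),10(14)-dien-8β-yl (2Z)-2-methylbut-2-enoate | C=C1C[C@@H](OC(=O)/C(C)=C\C)[C@@H](C(C)C)[C@@H]2C(C(C)=O)=C(OC)C[C@@H]12 | intermediate
17 | 4-hydroxy-3-methoxy-oplopa-3(5),10(14)-dien-8β-yl (2Z)-2-methylbut-2-enoate (both C4 epimers, which converge in the same flask) | C=C1C[C@@H](OC(=O)/C(C)=C\C)[C@@H](C(C)C)[C@@H]2C(C(C)O)=C(OC)C[C@@H]12 | intermediate
18 | (4Z)-3-oxo-oplopa-4,10(14)-dien-8β-yl (2Z)-2-methylbut-2-enoate, (1Z,3aR,6R,7S,7aR)-1-ethylidene-4-methylidene-2-oxo-7-(propan-2-yl)octahydro-1H-inden-6-yl ester | C=C1C[C@@H](OC(=O)/C(C)=C\C)[C@@H](C(C)C)[C@@H]2/C(=C/C)C(=O)C[C@@H]12 | intermediate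
19 | (4Z)-3β-hydroxy-oplopa-4,10(14)-dien-8β-yl (2Z)-2-methylbut-2-enoate (2S at the carbinol in indene numbering) | C=C1C[C@@H](OC(=O)/C(C)=C\C)[C@@H](C(C)C)[C@@H]2/C(=C/C)[C@@H](O)C[C@@H]12 | intermediate
20 | (4Z)-3β-acetoxy-oplopa-4,10(14)-dien-8β-yl (2Z)-2-methylbut-2-enoate | C=C1C[C@@H](OC(=O)/C(C)=C\C)[C@@H](C(C)C)[C@@H]2/C(=C/C)[C@@H](OC(C)=O)C[C@@H]12 | intermediate
21 | (1Z,2S,3aR,5S,6S,7S,7aR)-2-acetoxy-1-ethylidene-5-hydroxy-4-methylidene-7-(propan-2-yl)octahydro-1H-inden-6-yl (2Z)-2-methylbut-2-enoate (CNP0113604.1) | C=C1[C@H](O)[C@@H](OC(=O)/C(C)=C\C)[C@@H](C(C)C)[C@@H]2/C(=C/C)[C@@H](OC(C)=O)C[C@@H]12 | target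

## Step count and risks

Total step count: 11. Longest linear sequence: 10 steps (steps 1 and 3–11, from (S)-(+)-carvone); step 2 is a one-step side branch.

The three steps most likely to fail:

**Step 7 (ring contraction).** The migration terminus C5 is only secondary. BF3 may instead cleave the C4–O bond (hydride shift to the six-membered 3,5-dione), shift the methyl group, or give a fluorohydrin. The fallback runs the same 1,2-acyl shift as a radical process that needs no cation at C5. It sets out from 14. LiBr/AcOH (THF, 25 °C) opens the epoxide at C5 with inversion to give the 5β-bromo-4α-hydroxy ketone (bromohydrin) F3. Slow addition of Bu3SnH with AIBN (benzene, 80 °C) generates the C5 radical, which adds to the C3 carbonyl; the cyclopropyloxy radical reopens toward the tertiary α-hydroxy radical at C4 (Dowd–Beckwith-type 1,2-acyl migration, run here as a ring contraction). Hydrogen transfer gives the ring-contracted β-hydroxy ketone F4 as a mixture at C4/C5. MsCl/Et3N then DBU (CH2Cl2, 0 → 25 °C) eliminates to the Z enone. The route is rejoined at 18, and 15–17 are bypassed.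

**Step 3 (fragment union).** The C6/C7 diastereoselectivity of the Lewis-acid addition may be modest, and the acidic Nef hydrolysis can epimerise C7 or trigger premature cyclisation. The fallback fixes both centres in a concerted step and unmasks the aldehyde under near-neutral conditions. It sets out from 3 and 7. Heating without Lewis acid (toluene, 60 °C) gives the endo Diels–Alder adduct F1 (nitro endo, addition anti to the isopropenyl group). TBAF/AcOH (THF, 0 °C) cleaves the bridgehead silyl ether, and the β-nitro alkoxide fragments (retro-Henry) to the γ-nitro enone F2. NaOMe (1 equiv, MeOH, 0 °C) followed by buffered aqueous TiCl3/NH4OAc (reductive Nef) gives the aldehyde. The route is rejoined at 9.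

**Step 11 (late allylic hydroxylation).** Oxidation at the tertiary C1–H or at the ethylidene, or over-oxidation to the 9-ketone, would cost material at the last stage. The fallback moves the C–H oxidation to a substrate with only one electron-rich alkene and replaces the final chemoselective oxidation by a chemoselective acylation. It sets out from 18. SeO2 (0.3 equiv)/t-BuOOH (CH2Cl2, 25 °C) gives the 9α-hydroxy enone F5. Reduction as in step 9, with 3 equiv catecholborane, gives the 3β,9α-diol F6. Ac2O (1.1 equiv), pyridine, CH2Cl2, −20 °C acetylates the unhindered cyclopentyl allylic 3-OH in preference to the axial 9-OH flanked by the angelate. The route is rejoined at 21.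

Further compounds
F1 | step 3 | endo Diels–Alder adduct, trimethyl{[6-methyl-7-nitro-8-(propan-2-yl)-3-(prop-1-en-2-yl)bicyclo[2.2.2]oct-5-en-1-yl]oxy}silane | C[Si](C)(C)O[C@@]12C[C@@H](C(C)=C)[C@@H](C=C1C)[C@H](C(C)C)[C@H]2[N+](=O)[O-]
F2 | step 3 | γ-nitro enone, 2-methyl-4-(3-methyl-1-nitrobutan-2-yl)-5-(prop-1-en-2-yl)cyclohex-2-en-1-one with the configuration of 9 | [O-][N+](=O)C[C@@H](C(C)C)[C@@H]1C=C(C)C(=O)C[C@H]1C(C)=C
F3 | step 7 | 5β-bromo-4α-hydroxy-3-oxocadin-10(14)-en-8β-yl (2Z)-2-methylbut-2-enoate | C=C1C[C@@H](OC(=O)/C(C)=C\C)[C@@H](C(C)C)[C@@H]2[C@@H](Br)[C@](C)(O)C(=O)C[C@@H]12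
F4 | step 7 | 4-hydroxy-3-oxo-oplop-10(14)-en-8β-yl (2Z)-2-methylbut-2-enoate (C4/C5 epimers) | C=C1C[C@@H](OC(=O)/C(C)=C\C)[C@@H](C(C)C)[C@@H]2C(C(C)O)C(=O)C[C@@H]12
F5 | step 11 | (4Z)-9α-hydroxy-3-oxo-oplopa-4,10(14)-dien-8β-yl (2Z)-2-methylbut-2-enoate | C=C1[C@H](O)[C@@H](OC(=O)/C(C)=C\C)[C@@H](C(C)C)[C@@H]2/C(=C/C)C(=O)C[C@@H]12
F6 | step 11 | (4Z)-3β,9α-dihydroxy-oplopa-4,10(14)-dien-8β-yl (2Z)-2-methylbut-2-enoate | C=C1[C@H](O)[C@@H](OC(=O)/C(C)=C\C)[C@@H](C(C)C)[C@@H]2/C(=C/C)[C@@H](O)C[C@@H]12
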